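**Strategy.** Everything rests on opening ring C of unit 2 (the flavone bonded through C8; unit 1 is bonded through C3) at C4–C4a and O1–C2. Ring A of unit 2 is a phloroglucinol ring. Worn as a symmetric 2,6-dihydroxy-4-methoxyphenyl group on C3 of unit 1, its two free CH carbons are equivalent and only a hydroxyl beside the biaryl bond can become O1. Friedel–Crafts acylation with 4-methoxycinnamoyl chloride and oxa-Michael closure therefore give, in one operation, the 8-linked flavanone alone; dehydrogenation and demethylation finish. The precursor, a 3-arylflavone with all other phenols methylated, comes from Negishi coupling of a 3-iodoflavone with a bis-MOM arylzinc.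

Key step: step 6

Assumptions: 4',5,7-trimethoxyflavone (3) is taken as a purchasable compound. Flavanone 13 is racemic and its SMILES shows one enantiomer. The axis between the two units carries no descriptor in the target; slow rotation about it could show 13 as two diastereomers, which would converge in step 7.

**Step 1**
Reactants: 1 5-methoxyresorcinol
Product: 2 1-methoxy-3,5-bis(methoxymethoxy)benzene
Conditions: NaH, MOMCl, DMF, 0 °C → rt
Reagents that add atoms: chloromethyl methyl ether (MOMCl), COCCl
Why: Williamson ether synthesis: NaH turns both phenols into phenoxides, which displace chloride from the very reactive chloromethyl ether, and because 1 is symmetric only one bis-acetal can form.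

**Step 2**
Reactants: 3 5,7-dimethoxy-2-(4-methoxyphenyl)chromen-4-one (4',5,7-trimethoxyflavone)
Product: 5 3-iodo-5,7-dimethoxy-2-(4-methoxyphenyl)chromen-4-one, via 3-lithioflavone 4 (not isolated)
Conditions: LiN(iPr)2, THF, −78 °C; then I2, THF, −78 °C → 0 °C
Reagents that add atoms: iodine, II
Why: Deprotonation–iodination (the known lithiation of flavones at C3): the hindered amide base removes the only vinylic hydrogen, which is acidified by the neighbouring carbonyl that also chelates lithium, and iodine traps the vinyllithium at −78 °C before ring C can open, while the aryl methyl ethers are inert.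

**Step 3**
Reactants: 2 1-methoxy-3,5-bis(methoxymethoxy)benzene; 5 3-iodo-5,7-dimethoxy-2-(4-methoxyphenyl)chromen-4-one
Product: 8 5,7-dimethoxy-3-[4-methoxy-2,6-bis(methoxymethoxy)phenyl]-2-(4-methoxyphenyl)chromen-4-one, via aryllithium 6 (not isolated), via arylzinc chloride 7 (not isolated)
Conditions: 2, n-BuLi, THF, 0 °C → rt; ZnCl2, THF, 0 °C → rt; 5, Pd2(dba)3 (2 mol %), RuPhos (8 mol %), THF, 65 °C
Reagents that add atoms: none
Why: Directed ortho-metalation followed by Negishi cross-coupling: n-BuLi removes the hydrogen flanked by the two MOM ethers (double chelation, stronger than the single methoxy group), ZnCl2 turns the aryllithium into an arylzinc that leaves the chromone carbonyl alone, and zerovalent palladium with the bulky dialkylbiarylphosphine RuPhos, a catalyst type established for biaryls with four ortho substituents, joins it to C3 of the iodoflavone.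

**Step 4**
Reactants: 8 5,7-dimethoxy-3-[4-methoxy-2,6-bis(methoxymethoxy)phenyl]-2-(4-methoxyphenyl)chromen-4-one
Product: 9 3-(2,6-dihydroxy-4-methoxyphenyl)-5,7-dimethoxy-2-(4-methoxyphenyl)chromen-4-one
Conditions: 3 M HCl, MeOH, 55 °C
Reagents that add atoms: none
Why: Acid-catalysed acetal cleavage (transacetalisation to dimethoxymethane): the two MOM groups leave under conditions that touch neither the aryl methyl ethers nor the chromone, and the freed hydroxyls cannot close onto C2 of unit 1 because that would be a 5-endo-trig addition that destroys the pyranone conjugation.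

**Step 5**
Reactants: 10 (E)-4-methoxycinnamic acid
Product: 11 (E)-4-methoxycinnamoyl chloride
Conditions: (COCl)2, DMF (cat.), CH2Cl2, 0 °C → rt
Reagents that add atoms: oxalyl chloride, O=C(Cl)C(Cl)=O
Why: Acid chloride formation through the Vilsmeier-type chloroiminium salt from DMF and oxalyl chloride, which leaves the E double bond and the aryl ether untouched and gives only gaseous by-products, so that 11 can be used crude.

**Step 6**
Reactants: 9 3-(2,6-dihydroxy-4-methoxyphenyl)-5,7-dimethoxy-2-(4-methoxyphenyl)chromen-4-one; 11 (E)-4-methoxycinnamoyl chloride (1.05 equiv)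
Product: 13 (±)-8-[5,7-dimethoxy-2-(4-methoxyphenyl)-4-oxochromen-3-yl]-7-hydroxy-5-methoxy-2-(4-methoxyphenyl)chroman-4-one (racemic at C2), via chalcone 12 (not isolated)
Conditions: BF3·OEt2 (excess), 1,4-dioxane, 85 °C; then 1 M HCl, EtOH, 60 °C
Reagents that add atoms: none
Why: BF3 activates the acid chloride (or the aryl cinnamate formed first at a phenol, which then undergoes Fries rearrangement), and one of the two equivalent CH carbons of the dihydroxy-methoxyphenyl ring, ortho to a hydroxyl and to the methoxy group, attacks the acyl carbon to give the 2'-hydroxychalcone 12, which forms the C4–C4a bond of unit 2. The hydroxyl next to the new ketone, which is the one beside the biaryl bond, then adds to the acid-activated enone in a 6-endo-trig oxa-Michael closure that forms O1–C2, and the warm acidic work-up breaks any boron chelate and completes the closure. The closest known reaction type is the BF3-mediated cinnamoylation of phloroglucinol ethers such as 3,5-dimethoxyphenol, which gives 2'-hydroxychalcones and 5-methoxyflavanones. The stereocenter at C2 of unit 2 has no controlling element and should form racemic, which is harmless because step 7 removes it. The step needs selectivity between the aromatic rings and between an 8- and a 6-linkage: the free dihydroxy ring is far more nucleophilic than the fully methylated, carbonyl-deactivated ring A of unit 1, and the mirror symmetry of the nucleophile together with the methoxy group para to the biaryl bond leaves the 8-linked chromanone as the only possible ring closure. It also needs acylation to win over conjugate arylation at the β-carbon, which the acid chloride with BF3 (an acylium-like electrophile, used at about one equivalent) should favour.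

**Step 7**
Reactants: 13 (±)-8-[5,7-dimethoxy-2-(4-methoxyphenyl)-4-oxochromen-3-yl]-7-hydroxy-5-methoxy-2-(4-methoxyphenyl)chroman-4-one
Product: 14 8-[5,7-dimethoxy-2-(4-methoxyphenyl)-4-oxochromen-3-yl]-7-hydroxy-5-methoxy-2-(4-methoxyphenyl)chromen-4-one
Conditions: DDQ (2 equiv), 1,4-dioxane, reflux
Reagents that add atoms: none
Why: Quinone dehydrogenation: DDQ abstracts hydride from C2 of unit 2, a benzylic position next to oxygen and stabilised by the 4-methoxyphenyl group, and loss of the C3 proton gives the aromatic pyranone and removes the only stereocenter, while the 7-hydroxyl of unit 2, para to the carbonyl-bearing carbon, is a poor partner for phenol oxidation.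

**Step 8**
Reactants: 14 8-[5,7-dimethoxy-2-(4-methoxyphenyl)-4-oxochromen-3-yl]-7-hydroxy-5-methoxy-2-(4-methoxyphenyl)chromen-4-one
Product: 15 3,8'-biapigenin
Conditions: BBr3 (excess), CH2Cl2, −78 °C → rt; then MeOH, H2O
Reagents that add atoms: none
Why: Lewis acid ether cleavage (BBr3 demethylation): boron binds each ether oxygen and bromide removes the methyl group by SN2 attack, so all five aryl methyl ethers should fall, and the low temperature and absence of hot protic acid avoid opening and reclosure of ring C of the 5-hydroxy-8-aryl flavone (Wessely–Moser isomerisation to the 6-linked isomer).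

**Compound list**

1 | 5-methoxyresorcinol | COc1cc(O)cc(O)c1 | starting material
2 | 1-methoxy-3,5-bis(methoxymethoxy)benzene | COCOc1cc(OC)cc(OCOC)c1 | intermediate
3 | 5,7-dimethoxy-2-(4-methoxyphenyl)chromen-4-one (4',5,7-trimethoxyflavone) | COc1ccc(cc1)-c1cc(=O)c2c(OC)cc(OC)cc2o1 | starting material
4 | 3-lithio-5,7-dimethoxy-2-(4-methoxyphenyl)chromen-4-one | COc1ccc(cc1)-c1oc2cc(OC)cc(OC)c2c(=O)c1[Li] | intermediate (not isolated)
5 | 3-iodo-5,7-dimethoxy-2-(4-methoxyphenyl)chromen-4-one | COc1ccc(cc1)-c1oc2cc(OC)cc(OC)c2c(=O)c1I | intermediate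
6 | [4-methoxy-2,6-bis(methoxymethoxy)phenyl]lithium | [Li]c1c(OCOC)cc(OC)cc1OCOC | intermediate (not isolated)
7 | [4-methoxy-2,6-bis(methoxymethoxy)phenyl]zinc chloride | Cl[Zn]c1c(OCOC)cc(OC)cc1OCOC | intermediate (not isolated)
8 | 5,7-dimethoxy-3-[4-methoxy-2,6-bis(methoxymethoxy)phenyl]-2-(4-methoxyphenyl)chromen-4-one | COc1ccc(cc1)-c1oc2cc(OC)cc(OC)c2c(=O)c1-c1c(OCOC)cc(OC)cc1OCOC | intermediate
9 | 3-(2,6-dihydroxy-4-methoxyphenyl)-5,7-dimethoxy-2-(4-methoxyphenyl)chromen-4-one | COc1ccc(cc1)-c1oc2cc(OC)cc(OC)c2c(=O)c1-c1c(O)cc(OC)cc1O | intermediate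
10 | (E)-4-methoxycinnamic acid | COc1ccc(/C=C/C(=O)O)cc1 | starting material
11 | (E)-4-methoxycinnamoyl chloride | COc1ccc(/C=C/C(Cl)=O)cc1 | intermediate
12 | 3-{2,6-dihydroxy-4-methoxy-3-[(E)-3-(4-methoxyphenyl)prop-2-enoyl]phenyl}-5,7-dimethoxy-2-(4-methoxyphenyl)chromen-4-one (chalcone) | COc1ccc(cc1)-c1oc2cc(OC)cc(OC)c2c(=O)c1-c1c(O)cc(OC)c(C(=O)/C=C/c2ccc(OC)cc2)c1O | intermediate (not isolated)
13 | (±)-8-[5,7-dimethoxy-2-(4-methoxyphenyl)-4-oxochromen-3-yl]-7-hydroxy-5-methoxy-2-(4-methoxyphenyl)chroman-4-one (racemic, one enantiomer drawn) | COc1ccc(cc1)-c1oc2cc(OC)cc(OC)c2c(=O)c1-c1c(O)cc(OC)c2c1O[C@H](c1ccc(OC)cc1)CC2=O | intermediate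
14 | 8-[5,7-dimethoxy-2-(4-methoxyphenyl)-4-oxochromen-3-yl]-7-hydroxy-5-methoxy-2-(4-methoxyphenyl)chromen-4-one | COc1ccc(cc1)-c1oc2cc(OC)cc(OC)c2c(=O)c1-c1c(O)cc(OC)c2c1oc(-c1ccc(OC)cc1)cc2=O | intermediate
15 | 3,8'-biapigenin | O=c1c(-c2c(O)cc(O)c3c(=O)cc(-c4ccc(O)cc4)oc23)c(-c2ccc(O)cc2)oc2cc(O)cc(O)c12 | target

**Step count.** Total: 8 steps. Longest linear sequence: 6 steps (1 → 2 → 8 → 9 → 13 → 14 → 15; steps 1, 3, 4, 6, 7, 8).

**Steps most likely to fail**

Step 6. The electron-rich ring may add to the β-carbon of the cinnamoyl group (conjugate Friedel–Crafts alkylation followed by lactonisation) instead of being acylated, or a second acylation may follow at the remaining ring CH. The fallback sets out from 9 and comes back at 13, and builds the three-carbon bridge by aldol chemistry instead: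
- C-acetylation of 9 (Ac2O, BF3·OEt2, 70 °C; same symmetry argument) should give 3-(3-acetyl-2,6-dihydroxy-4-methoxyphenyl)-5,7-dimethoxy-2-(4-methoxyphenyl)chromen-4-one F1.
- The hydroxyl that is not hydrogen-bonded to the acetyl group is capped (MOMCl, iPr2NEt, CH2Cl2) to give 3-[3-acetyl-2-hydroxy-4-methoxy-6-(methoxymethoxy)phenyl]-5,7-dimethoxy-2-(4-methoxyphenyl)chromen-4-one F2.
- Claisen–Schmidt condensation with 4-methoxybenzaldehyde (KOH, EtOH, rt) gives the MOM-protected chalcone 3-{2-hydroxy-4-methoxy-6-(methoxymethoxy)-3-[(E)-3-(4-methoxyphenyl)prop-2-enoyl]phenyl}-5,7-dimethoxy-2-(4-methoxyphenyl)chromen-4-one F3.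
- HCl in MeOH at reflux removes the MOM group and closes the chalcone to flavanone 13.

Step 3. Transmetalation and reductive elimination at carbons flanked on both sides may be too slow, so that hydrodeiodination of the iodoflavone and homocoupling take over. The fallback sets out from 2 (through arylzinc 7) and comes back at 8. It forms the aryl–C3 bond on a chromone that has no 2-aryl group and then rebuilds ring C of unit 1:
- 2-Hydroxy-4,6-dimethoxyacetophenone and N,N-dimethylformamide dimethyl acetal (95 °C) give the enaminone (E)-3-(dimethylamino)-1-(2-hydroxy-4,6-dimethoxyphenyl)prop-2-en-1-one F4.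
- Iodine (pyridine, CHCl3, rt) cyclises it to 3-iodo-5,7-dimethoxychromen-4-one F5.
- Negishi coupling of 7 with this unhindered iodide (same catalyst) gives the isoflavone 5,7-dimethoxy-3-[4-methoxy-2,6-bis(methoxymethoxy)phenyl]chromen-4-one F6.
- Aqueous KOH in EtOH at reflux opens the isoflavone with loss of C2 as formate to the deoxybenzoin 1-(2-hydroxy-4,6-dimethoxyphenyl)-2-[4-methoxy-2,6-bis(methoxymethoxy)phenyl]ethanone F7.
- 4-Methoxybenzoyl chloride with K2CO3 in acetone at reflux (O-aroylation, Baker–Venkataraman acyl shift, cyclodehydration) delivers 8.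

Step 7. Hydride abstraction may be slow, with oxidation of the free phenol by the quinone competing. The fallback sets out from 13 and comes back at 15, and caps the phenol before a different oxidation:
- Methylation (MeI, K2CO3, acetone, reflux) gives (±)-8-[5,7-dimethoxy-2-(4-methoxyphenyl)-4-oxochromen-3-yl]-5,7-dimethoxy-2-(4-methoxyphenyl)chroman-4-one F8.
- Iodine (catalytic) in DMSO at 130 °C (α-iodination and elimination) gives the hexamethyl ether 8-[5,7-dimethoxy-2-(4-methoxyphenyl)-4-oxochromen-3-yl]-5,7-dimethoxy-2-(4-methoxyphenyl)chromen-4-one F9.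
- BBr3 under the conditions of step 8 cleaves all six methyl ethers to 15.

**Further compounds**

F1 | step 6 | 3-(3-acetyl-2,6-dihydroxy-4-methoxyphenyl)-5,7-dimethoxy-2-(4-methoxyphenyl)chromen-4-one | COc1ccc(cc1)-c1oc2cc(OC)cc(OC)c2c(=O)c1-c1c(O)cc(OC)c(C(C)=O)c1O
F2 | step 6 | 3-[3-acetyl-2-hydroxy-4-methoxy-6-(methoxymethoxy)phenyl]-5,7-dimethoxy-2-(4-methoxyphenyl)chromen-4-one | COc1ccc(cc1)-c1oc2cc(OC)cc(OC)c2c(=O)c1-c1c(OCOC)cc(OC)c(C(C)=O)c1O
F3 | step 6 | 3-{2-hydroxy-4-methoxy-6-(methoxymethoxy)-3-[(E)-3-(4-methoxyphenyl)prop-2-enoyl]phenyl}-5,7-dimethoxy-2-(4-methoxyphenyl)chromen-4-one | COc1ccc(cc1)-c1oc2cc(OC)cc(OC)c2c(=O)c1-c1c(OCOC)cc(OC)c(C(=O)/C=C/c2ccc(OC)cc2)c1O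
F4 | step 3 | (E)-3-(dimethylamino)-1-(2-hydroxy-4,6-dimethoxyphenyl)prop-2-en-1-one | CN(C)/C=C/C(=O)c1c(O)cc(OC)cc1OC
F5 | step 3 | 3-iodo-5,7-dimethoxychromen-4-one | O=c1c(I)coc2cc(OC)cc(OC)c12
F6 | step 3 | 5,7-dimethoxy-3-[4-methoxy-2,6-bis(methoxymethoxy)phenyl]chromen-4-one | COCOc1cc(OC)cc(OCOC)c1-c1coc2cc(OC)cc(OC)c2c1=O
F7 | step 3 | 1-(2-hydroxy-4,6-dimethoxyphenyl)-2-[4-methoxy-2,6-bis(methoxymethoxy)phenyl]ethanone | COCOc1cc(OC)cc(OCOC)c1CC(=O)c1c(O)cc(OC)cc1OC
F8 | step 7 | (±)-8-[5,7-dimethoxy-2-(4-methoxyphenyl)-4-oxochromen-3-yl]-5,7-dimethoxy-2-(4-methoxyphenyl)chroman-4-one (racemic, one enantiomer drawn) | COc1ccc(cc1)-c1oc2cc(OC)cc(OC)c2c(=O)c1-c1c(OC)cc(OC)c2c1O[C@H](c1ccc(OC)cc1)CC2=O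
F9 | step 7 | 8-[5,7-dimethoxy-2-(4-methoxyphenyl)-4-oxochromen-3-yl]-5,7-dimethoxy-2-(4-methoxyphenyl)chromen-4-one | COc1ccc(cc1)-c1oc2cc(OC)cc(OC)c2c(=O)c1-c1c(OC)cc(OC)c2c1oc(-c1ccc(OC)cc1)cc2=O
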